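**Retrosynthetic overview**
- The target comes from global desilylation of its tris-TBS ether; the (Z)-benzylidene is installed last by vinylogous aldol condensation of a 3,4-disubstituted furan-2(5H)-one with 3-bromo-4-hydroxybenzaldehyde.
- The furanone comes from Baeyer–Villiger O-insertion into a 2-alkyl-3-aryl-cyclobutenone. That four-membered ring, which supplies all four lactone carbons, is made by regioselective [2+2] cycloaddition of dichloroketene to an aryl alkyne (key step).
- The aryl alkyne comes from Sonogashira coupling of a terminal propargylic silyl ether with a protected 2-bromo-4-iodophenol.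
- The terminal alkyne comes from (S)-4-hydroxymandelic acid by ring dibromination, double methylation, silylation and ester-to-alkyne homologation; the carbinol stereocentre is bought and only carried.
- Ring order: cyclobutenone ([2+2]), then butenolide (ring expansion), then exocyclic alkene.

Assumption: the target is (S) at the carbinol and (Z) at the exocyclic alkene (from the SMILES), and enantiopure (S)-4-hydroxymandelic acid (1) is purchased.

**Step 1**
Reactants: 1, (S)-4-hydroxymandelic acid
Product: 2, (2S)-2-(3,5-dibromo-4-hydroxyphenyl)-2-hydroxyacetic acid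
Conditions: NBS (2.05 equiv), MeCN, 0 °C to rt
Reagents that add atoms: N-bromosuccinimide, O=C1CCC(=O)N1Br
Why: Electrophilic aromatic bromination of a para-substituted phenol goes cleanly to both ortho positions and is much faster than any reaction at the side chain; the stereocentre is untouched.

**Step 2**
Reactants: 2
Product: 3, methyl (2S)-2-(3,5-dibromo-4-methoxyphenyl)-2-hydroxyacetate
Conditions: MeI (3 equiv), K2CO3, acetone, rt to 40 °C
Reagents that add atoms: iodomethane, CI (two methyl groups)
Why: SN2 O-alkylation of the carboxylate and the acidic 2,6-dibromophenoxide in one pot; the secondary alcohol is not deprotonated by carbonate, and these weakly basic heterogeneous conditions should not epimerise the mandelate.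

**Step 3**
Reactants: 3
Product: 4, methyl (2S)-2-{[tert-butyl(dimethyl)silyl]oxy}-2-(3,5-dibromo-4-methoxyphenyl)acetate
Conditions: TBSCl, imidazole, DMF, rt
Reagents that add atoms: TBSCl, CC(C)(C)[Si](C)(C)Cl
Why: Standard silylation of a secondary alcohol; it protects the carbinol for the reduction and ketene steps.

**Step 4**
Reactants: 4
Product: 5, tert-butyl{[(1R)-1-(3,5-dibromo-4-methoxyphenyl)prop-2-yn-1-yl]oxy}dimethylsilane (same spatial arrangement; the descriptor becomes R only because aryl now outranks ethynyl)
Conditions: DIBAL-H, CH2Cl2, −78 °C; then MeOH, K2CO3, Ohira–Bestmann reagent, −78 to 0 °C (one pot, aldehyde not isolated)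
Reagents that add atoms: dimethyl (1-diazo-2-oxopropyl)phosphonate, CC(=O)C(=[N+]=[N-])P(=O)(OC)OC (one carbon)
Why: Partial reduction of the α-silyloxy ester to the aldehyde, then Seyferth–Gilbert homologation (Ohira–Bestmann variant) to the terminal alkyne; the existing stereocentre is carried through, with the labile aldehyde kept cold and consumed in situ.

**Step 5**
Reactants: 6, 2-bromo-4-iodophenol
Product: 7, (2-bromo-4-iodophenoxy)(tert-butyl)dimethylsilane
Conditions: TBSCl, imidazole, CH2Cl2, rt
Reagents that add atoms: TBSCl, CC(C)(C)[Si](C)(C)Cl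
Why: Phenol silylation, so the phenol is not acylated in the ketene step.

**Step 6**
Reactants: 5 and 7
Product: 8, tert-butyl{2-bromo-4-[(3S)-3-{[tert-butyl(dimethyl)silyl]oxy}-3-(3,5-dibromo-4-methoxyphenyl)prop-1-yn-1-yl]phenoxy}dimethylsilane
Conditions: PdCl2(PPh3)2 (2 mol%), CuI (4 mol%), Et3N, THF, rt
Reagents that add atoms: none
Why: Sonogashira coupling; at rt oxidative addition is selective for C–I over the three C–Br bonds, and the stereocentre is not involved.

**Step 7 (key step)**
Reactants: 8
Product: 9, 3-[3-bromo-4-(TBS-oxy)phenyl]-2-[(S)-(TBS-oxy)(3,5-dibromo-4-methoxyphenyl)methyl]-4,4-dichlorocyclobut-2-en-1-one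
Conditions: Cl3CCOCl, Zn–Cu, DME, Et2O, rt
Reagents that add atoms: trichloroacetyl chloride, ClC(Cl)(Cl)C(Cl)=O (gives dichloroketene, ClC(Cl)=C=O, in situ)
Why: Thermal [2+2] ketene–alkyne cycloaddition; the ketene carbonyl carbon bonds to the alkyne carbon remote from the p-silyloxyaryl group so that developing positive charge is benzylic, which puts the carbinol-bearing carbon next to C=O and the aryl-bearing carbon next to CCl2.

**Step 8**
Reactants: 9
Product: 10, 3-[3-bromo-4-(TBS-oxy)phenyl]-2-[(S)-(TBS-oxy)(3,5-dibromo-4-methoxyphenyl)methyl]cyclobut-2-en-1-one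
Conditions: Zn dust, AcOH, TMEDA, EtOH, 0 °C to rt
Reagents that add atoms: none
Why: Reductive dechlorination of the α,α-dichloroketone through its zinc enolate; aryl bromides and silyl ethers are inert under these conditions.

**Step 9**
Reactants: 10
Product: 11, 4-[3-bromo-4-(TBS-oxy)phenyl]-3-[(S)-(TBS-oxy)(3,5-dibromo-4-methoxyphenyl)methyl]furan-2(5H)-one
Conditions: mCPBA, NaHCO3, CH2Cl2, 0 °C to rt
Reagents that add atoms: mCPBA, OOC(=O)c1cccc(Cl)c1 (one oxygen)
Why: Strain-driven Baeyer–Villiger ring expansion in which the sp3 CH2 is expected to migrate in preference to the conjugated alkenyl carbon (see risk list), giving the α,β-unsaturated γ-lactone with the carbinol substituent at C3 and the aryl at C4.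

**Step 10**
Reactants: 11 and 12, 3-bromo-4-hydroxybenzaldehyde
Product: 13, (5Z)-4-[3-bromo-4-(TBS-oxy)phenyl]-5-[3-bromo-4-(TBS-oxy)benzylidene]-3-[(S)-(TBS-oxy)(3,5-dibromo-4-methoxyphenyl)methyl]furan-2(5H)-one
Conditions: TBSOTf (3.5 equiv), i-Pr2NEt, CH2Cl2, 0 °C to rt; then DBU, rt
Reagents that add atoms: TBSOTf, CC(C)(C)[Si](C)(C)OS(=O)(=O)C(F)(F)F (silylates the aldehyde phenol in situ)
Why: Vinylogous Mukaiyama aldol of the in-situ 2-silyloxyfuran at C5 followed by DBU-mediated E1cB loss of silanol; the Z alkene is the thermodynamic isomer because it avoids the clash between the benzylidene aryl and the C4 aryl.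

**Step 11**
Reactants: 13
Product: 14, (5Z)-4-(3-bromo-4-hydroxyphenyl)-5-(3-bromo-4-hydroxybenzylidene)-3-[(S)-(3,5-dibromo-4-methoxyphenyl)(hydroxy)methyl]furan-2(5H)-one (target)
Conditions: HF·pyridine, pyridine/THF, 0 °C to rt
Reagents that add atoms: none
Why: Fluoride desilylation removes all three TBS groups under buffered, non-basic conditions, which avoids phenoxide-assisted ionisation of the allylic benzylic carbinol; the methyl ether and lactone are untouched.

**Compound list**
1 | (S)-4-hydroxymandelic acid | Oc1ccc([C@H](O)C(=O)O)cc1 | starting material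
2 | (2S)-2-(3,5-dibromo-4-hydroxyphenyl)-2-hydroxyacetic acid | Oc1c(Br)cc([C@H](O)C(=O)O)cc1Br | intermediate
3 | methyl (2S)-2-(3,5-dibromo-4-methoxyphenyl)-2-hydroxyacetate | COc1c(Br)cc([C@H](O)C(=O)OC)cc1Br | intermediate
4 | methyl (2S)-2-(TBS-oxy)-2-(3,5-dibromo-4-methoxyphenyl)acetate | COc1c(Br)cc([C@H](O[Si](C)(C)C(C)(C)C)C(=O)OC)cc1Br | intermediate
5 | tert-butyl{[(1R)-1-(3,5-dibromo-4-methoxyphenyl)prop-2-yn-1-yl]oxy}dimethylsilane | COc1c(Br)cc([C@H](O[Si](C)(C)C(C)(C)C)C#C)cc1Br | intermediate
6 | 2-bromo-4-iodophenol | Oc1ccc(I)cc1Br | starting material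
7 | (2-bromo-4-iodophenoxy)(tert-butyl)dimethylsilane | CC(C)(C)[Si](C)(C)Oc1ccc(I)cc1Br | intermediate
8 | (S)-diaryl propargylic bis-silyl ether (internal alkyne) | COc1c(Br)cc([C@H](O[Si](C)(C)C(C)(C)C)C#Cc2ccc(O[Si](C)(C)C(C)(C)C)c(Br)c2)cc1Br | intermediate
9 | 4,4-dichlorocyclobutenone | COc1c(Br)cc([C@H](O[Si](C)(C)C(C)(C)C)C2=C(c3ccc(O[Si](C)(C)C(C)(C)C)c(Br)c3)C(Cl)(Cl)C2=O)cc1Br | intermediate
10 | cyclobutenone | COc1c(Br)cc([C@H](O[Si](C)(C)C(C)(C)C)C2=C(c3ccc(O[Si](C)(C)C(C)(C)C)c(Br)c3)CC2=O)cc1Br | intermediate
11 | 3,4-disubstituted furan-2(5H)-one | COc1c(Br)cc([C@H](O[Si](C)(C)C(C)(C)C)C2=C(c3ccc(O[Si](C)(C)C(C)(C)C)c(Br)c3)COC2=O)cc1Br | intermediate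
12 | 3-bromo-4-hydroxybenzaldehyde | O=Cc1ccc(O)c(Br)c1 | starting material
13 | tris-TBS (Z)-benzylidene butenolide | COc1c(Br)cc([C@H](O[Si](C)(C)C(C)(C)C)C2=C(c3ccc(O[Si](C)(C)C(C)(C)C)c(Br)c3)/C(=C/c3ccc(O[Si](C)(C)C(C)(C)C)c(Br)c3)OC2=O)cc1Br | intermediate
14 | CID71459453 | COc1c(Br)cc([C@H](O)C2=C(c3ccc(O)c(Br)c3)/C(=C/c3ccc(O)c(Br)c3)OC2=O)cc1Br | target

**Totals**
Total steps: 11. Longest linear sequence: 10 (steps 1–4, then 6–11; step 5 is a side-branch protection).

**Three steps most likely to fail**
1. Step 4. The α-aryl-α-silyloxy aldehyde can partly racemise under K2CO3/MeOH, which would erode the only stereocentre. Fallback: isolate the aldehyde cold and use base-free Ramirez dibromo-olefination (CBr4, PPh3, Zn); then form 8 directly by Pd-catalysed Suzuki coupling of the gem-dibromoalkene with the arylboronic acid analogue of 7 and dehydrobromination. This replaces steps 4 and 6.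
2. Step 9. Alkenyl migration or enone epoxidation could compete with CH2 migration in the Baeyer–Villiger step; I have not verified a direct precedent for this substitution pattern. Fallback: hydrolyse dichloride 9 to the cyclobutenedione (Ag(I), aqueous acetone), reduce the more electrophilic carbonyl (the one next to the aryl-bearing carbon), and heat the resulting 4-hydroxycyclobutenone. Its 4π-electrocyclic ring opening to a hydroxy vinylketene followed by lactonisation gives 11.
3. Step 10. The 2-oxidofuran intermediate could expel the C3-side carbinol silyl ether instead of the C5-side one, or the condensation could stall. Fallback: separate the two events. Run a low-temperature vinylogous aldol, isolate the C5 carbinol, and dehydrate it by syn-elimination with Burgess reagent, so no dienolate is generated next to a leaving group on the stereocentre.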